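Ring C is cut between the carbonyl carbon C4 and the arene carbon C4a. In the key step an aryllithium at C4a, made by bromine–lithium exchange, adds to a tethered N-methoxy-N-methylamide (Parham cyclization), closing ring C; the ketone appears only on acidic quench, so C2 cannot racemise through the chalcone. The step exploits that C4a lies ortho to the ether oxygen O1 of ring A and that C4a and C6 are equivalent in 4,6-dibromoresorcinol: one bromine closes the ring, the other is kept for the C6 prenyl group. The precursor is an open-chain (S)-β-aryloxy amide, its C2 centre set by transfer hydrogenation and Mitsunobu inversion.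

Key step: step 4

Remark: flavanone numbering is used, also for the corresponding atoms of the open-chain precursors (O1, C2–C4, C4a, C5–C8, C8a; ring A fused benzene, ring B 4-methoxyphenyl, ring C pyranone); the 7-hydroxyl is carried unprotected, and compounds 1 and 4 and tributyl(3-methylbut-2-en-1-yl)stannane are taken as commercial.

Step 1
Reactants: 1 ethyl 3-(4-methoxyphenyl)-3-oxopropanoate
Product: 2 ethyl (R)-3-hydroxy-3-(4-methoxyphenyl)propanoate
Conditions: RuCl[(R,R)-TsDPEN](p-cymene) (1 mol %), HCO2H/Et3N 5:2, DMF, 40 °C
Reagents that add atoms: none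
Why: Noyori asymmetric transfer hydrogenation, in which the (R,R)-TsDPEN ruthenium hydride reduces the aryl ketone through the CH/π-organised six-membered transition state and should give the (R)-carbinol, as it does with aryl alkyl ketones, leaving the ester untouched.

Step 2
Reactants: 2 ethyl (R)-3-hydroxy-3-(4-methoxyphenyl)propanoate
Product: 3 (R)-3-hydroxy-N-methoxy-3-(4-methoxyphenyl)-N-methylpropanamide
Conditions: MeNH(OMe)·HCl (2.5 equiv), i-PrMgCl (6 equiv), THF, −20 to 0 °C; then cold 0.5 M HCl to pH 5
Reagents that add atoms: N,O-dimethylhydroxylamine hydrochloride, CNOC.Cl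
Why: Aminolysis of the ester by the chloromagnesium amide of N,O-dimethylhydroxylamine, with the carbinol masked in the flask as its magnesium alkoxide and the carbinol carbon not involved, so the (R) configuration should be kept.

Step 3
Reactants: 3 (R)-3-hydroxy-N-methoxy-3-(4-methoxyphenyl)-N-methylpropanamide; 4 4,6-dibromobenzene-1,3-diol (3 equiv)
Product: 6 (S)-3-(2,4-dibromo-5-hydroxyphenoxy)-N-methoxy-3-(4-methoxyphenyl)-N-methylpropanamide, via alkoxyphosphonium salt 5 (not isolated)
Conditions: PPh3 (1.3 equiv), DIAD (1.3 equiv), THF–toluene 1:2, −20 to 0 °C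
Reagents that add atoms: none
Why: Mitsunobu etherification, in which one of the two equivalent hydroxyls of the symmetric, acidic dibromophenol (in excess to hold back double alkylation) displaces the alkoxyphosphonium group by SN2 with inversion, turning the (R)-carbinol into the (S)-aryl ether, while the weakly α-acidic amide and the cold, weakly polar medium should hold back dehydration and ionisation.

Step 4
Reactants: 6 (S)-3-(2,4-dibromo-5-hydroxyphenoxy)-N-methoxy-3-(4-methoxyphenyl)-N-methylpropanamide
Product: 10 (S)-6-bromo-7-hydroxy-2-(4-methoxyphenyl)chroman-4-one, via sodium aryloxide 7 (not isolated), via aryllithium 8 (not isolated), via tetrahedral adduct 9 (not isolated)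
Conditions: NaH (1.0 equiv), THF, 0 °C; t-BuLi (2.1 equiv), −90 °C, 20 min; AcOH in THF at −90 °C, then warm to rt
Reagents that add atoms: none
Why: Parham cyclization (cycliacylation of an aryllithium onto an N-methoxy-N-methylamide): after the phenol is taken to its sodium salt, t-BuLi exchanges the C4a–Br bond (the second equivalent destroys t-BuBr) and the aryllithium adds to the amide carbonyl to give the lithium-chelated tetrahedral adduct, which releases the ketone only on the cold acetic acid quench. Ring C closes by a 6-exo-trig attack that forms the C4–C4a bond. No stereocentre is created in the product (the hemiaminal carbon of 9 is transient), and C2, set in step 3, is not involved; because no enolisable ketone exists while the mixture is basic, the ring opening to the chalcone that racemises flavanones has no path. The step needs site selectivity between the two C–Br bonds and exchange faster than proton abstraction at C3: the bromine at C4a is activated by the ortho ether oxygen O1 and lies next to the lithium-binding amide side chain, whereas the bromine at C6 sits ortho to the electron-rich aryloxide and should exchange far more slowly, and at −90 °C bromine–lithium exchange outruns deprotonation. The anionic closure also avoids the acid of a Friedel–Crafts acylation, which would ionise the p-methoxybenzylic C2–O1 bond.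

Step 5
Reactants: 10 (S)-6-bromo-7-hydroxy-2-(4-methoxyphenyl)chroman-4-one
Product: 11 (S)-6-bromo-7-hydroxy-8-iodo-2-(4-methoxyphenyl)chroman-4-one
Conditions: NIS (1.05 equiv), DMF, 0 °C to rt, dark
Reagents that add atoms: N-iodosuccinimide, O=C1CCC(=O)N1I
Why: Electrophilic aromatic iodination of the free phenol, for which C8 is the only open position ortho to the 7-hydroxyl (C6 carries bromine, C5 is meta to both oxygens), while without added acid ring B and C3 should not react and C2 is untouched.

Step 6
Reactants: 11 (S)-6-bromo-7-hydroxy-8-iodo-2-(4-methoxyphenyl)chroman-4-one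
Product: 13 (S)-7-hydroxy-2-(4-methoxyphenyl)-6,8-bis(3-methylbut-2-en-1-yl)chroman-4-one, via monoprenyl bromide 12 (not isolated)
Conditions: Bu3SnCH2CH=CMe2 (3 equiv), Pd(PPh3)4 (10 mol %), DMF, 95 °C
Reagents that add atoms: tributyl(3-methylbut-2-en-1-yl)stannane, CCCC[Sn](CCCC)(CCCC)CC=C(C)C
Why: Twofold Stille coupling, in which oxidative addition at C8–I and then at C6–Br, transmetalation from the prenylstannane and reductive elimination at the unsubstituted allyl terminus should give the two linear 3-methylbut-2-enyl groups under neutral conditions that leave C2 and the free phenol alone.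

Compound list
1 | ethyl 3-(4-methoxyphenyl)-3-oxopropanoate | CCOC(=O)CC(=O)c1ccc(OC)cc1 | starting material
2 | ethyl (R)-3-hydroxy-3-(4-methoxyphenyl)propanoate | COc1ccc([C@H](O)CC(=O)OCC)cc1 | intermediate
3 | (R)-3-hydroxy-N-methoxy-3-(4-methoxyphenyl)-N-methylpropanamide | COc1ccc([C@H](O)CC(=O)N(C)OC)cc1 | intermediate
4 | 4,6-dibromobenzene-1,3-diol (4,6-dibromoresorcinol) | Oc1cc(O)c(Br)cc1Br | starting material
5 | alkoxytriphenylphosphonium salt of 3, counter-ion the monoaryloxide of 4 (formed in the flask) | COc1ccc([C@H](O[P+](c2ccccc2)(c2ccccc2)c2ccccc2)CC(=O)N(C)OC)cc1.[O-]c1cc(O)c(Br)cc1Br | intermediate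
6 | (S)-3-(2,4-dibromo-5-hydroxyphenoxy)-N-methoxy-3-(4-methoxyphenyl)-N-methylpropanamide | COc1ccc([C@@H](Oc2cc(O)c(Br)cc2Br)CC(=O)N(C)OC)cc1 | intermediate
7 | sodium aryloxide of 6 (formed in the flask) | COc1ccc([C@@H](Oc2cc([O-])c(Br)cc2Br)CC(=O)N(C)OC)cc1.[Na+] | intermediate
8 | aryllithium at C4a, sodium aryloxide form (formed in the flask) | COc1ccc([C@@H](Oc2cc([O-])c(Br)cc2[Li])CC(=O)N(C)OC)cc1.[Na+] | intermediate
9 | tetrahedral lithium N-methoxy-N-methyl hemiaminalate, sodium aryloxide form, mixture at C4 (formed in the flask) | COc1ccc([C@@H]2CC(O[Li])(N(C)OC)c3cc(Br)c([O-])cc3O2)cc1.[Na+] | intermediate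
10 | (S)-6-bromo-7-hydroxy-2-(4-methoxyphenyl)chroman-4-one | COc1ccc([C@@H]2CC(=O)c3cc(Br)c(O)cc3O2)cc1 | intermediate
11 | (S)-6-bromo-7-hydroxy-8-iodo-2-(4-methoxyphenyl)chroman-4-one | COc1ccc([C@@H]2CC(=O)c3cc(Br)c(O)c(I)c3O2)cc1 | intermediate
12 | (S)-6-bromo-7-hydroxy-2-(4-methoxyphenyl)-8-(3-methylbut-2-en-1-yl)chroman-4-one (formed in the flask) | COc1ccc([C@@H]2CC(=O)c3cc(Br)c(O)c(CC=C(C)C)c3O2)cc1 | intermediate
13 | (S)-7-hydroxy-2-(4-methoxyphenyl)-6,8-bis(3-methylbut-2-en-1-yl)chroman-4-one (the target flavanone) | COc1ccc([C@@H]2CC(=O)c3cc(CC=C(C)C)c(O)c(CC=C(C)C)c3O2)cc1 | target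

Total step count: 6. Longest linear sequence: 6 steps (1 to 13).

Steps most likely to fail

Step 4. The bromine–lithium exchange may lose site selectivity (lithiation at the C–Br bond next to the aryloxide). It may also be slowed so far by the electron-rich aryloxide ring that proton transfer from the α-methylene and β-elimination of the aryloxide compete. The fallback replaces the symmetry-based ring A by a protected ring A with a single halogen; it sets out from 3 and comes back at 13. Mitsunobu etherification of 3 with commercial 5-(benzyloxy)-2-bromophenol should give (S)-3-[5-(benzyloxy)-2-bromophenoxy]-N-methoxy-3-(4-methoxyphenyl)-N-methylpropanamide F1. With one bromine and no aryloxide the exchange (t-BuLi, THF, −95 °C, AcOH quench) is unambiguous and should close ring C by the same C4–C4a bond to (S)-7-(benzyloxy)-2-(4-methoxyphenyl)chroman-4-one F2. Hydrogenolysis (H2, Pd/C, EtOAc) should give (S)-7-hydroxy-2-(4-methoxyphenyl)chroman-4-one F3, and twofold iodination (NIS, 2.1 equiv, DMF) should give (S)-7-hydroxy-6,8-diiodo-2-(4-methoxyphenyl)chroman-4-one F4. The twofold Stille coupling of step 6 then leads to 13.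

Step 3. Partial ionisation of the p-methoxybenzylic alkoxyphosphonium salt may erode the inversion, and base-induced dehydration may lead to the cinnamamide. The fallback sets the stereocentre after ring closure by asymmetric conjugate arylation, so no substitution at a benzylic carbon is needed; it sets out from 4 and comes back at 10. Mitsunobu etherification of 4 (excess) with the primary carbinol 3-hydroxy-N-methoxy-N-methylpropanamide should give 3-(2,4-dibromo-5-hydroxyphenoxy)-N-methoxy-N-methylpropanamide F5. The ring closure of step 4 (NaH; t-BuLi, −90 °C; AcOH) should give 6-bromo-7-hydroxychroman-4-one F6. Aerobic dehydrogenation (Pd(OCOCF3)2, DMSO, O2, AcOH, 80 °C) should give 6-bromo-7-hydroxy-4H-chromen-4-one F7. Conjugate addition of 4-methoxyphenylboronic acid, catalysed by Pd(OCOCF3)2 and (R)-4-tert-butyl-2-(pyridin-2-yl)-4,5-dihydrooxazole (NH4PF6, H2O, 1,2-dichloroethane, 60 °C), should then give 10. The (R)-ligand is the enantiomer expected, by analogy with cyclic enones, to deliver the aryl group to the face that gives (2S).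

Step 6. Allylic transposition during transmetalation or reductive elimination may give 1,1-dimethylallyl groups, and slow oxidative addition at the electron-rich C6–Br bond may end in protodebromination. The fallback brings in unsubstituted allyl groups, which have no regiochemical issue, and builds the trisubstituted alkenes by metathesis; it sets out from 11 and comes back at 13. Twofold Stille coupling of 11 with allyltributylstannane (Pd(PPh3)4, DMF, 95 °C) should give (S)-6,8-diallyl-7-hydroxy-2-(4-methoxyphenyl)chroman-4-one F8. Cross metathesis with 2-methylbut-2-ene (second-generation Grubbs catalyst, CH2Cl2, 40 °C) should convert both allyl groups into 3-methylbut-2-enyl groups and give 13.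

Further compounds
F1 | step 4 | (S)-3-[5-(benzyloxy)-2-bromophenoxy]-N-methoxy-3-(4-methoxyphenyl)-N-methylpropanamide | COc1ccc([C@@H](Oc2cc(OCc3ccccc3)ccc2Br)CC(=O)N(C)OC)cc1
F2 | step 4 | (S)-7-(benzyloxy)-2-(4-methoxyphenyl)chroman-4-one | COc1ccc([C@@H]2CC(=O)c3ccc(OCc4ccccc4)cc3O2)cc1
F3 | step 4 | (S)-7-hydroxy-2-(4-methoxyphenyl)chroman-4-one | COc1ccc([C@@H]2CC(=O)c3ccc(O)cc3O2)cc1
F4 | step 4 | (S)-7-hydroxy-6,8-diiodo-2-(4-methoxyphenyl)chroman-4-one | COc1ccc([C@@H]2CC(=O)c3cc(I)c(O)c(I)c3O2)cc1
F5 | step 3 | 3-(2,4-dibromo-5-hydroxyphenoxy)-N-methoxy-N-methylpropanamide | CON(C)C(=O)CCOc1cc(O)c(Br)cc1Br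
F6 | step 3 | 6-bromo-7-hydroxychroman-4-one | O=C1CCOc2cc(O)c(Br)cc12
F7 | step 3 | 6-bromo-7-hydroxy-4H-chromen-4-one | O=c1ccoc2cc(O)c(Br)cc12
F8 | step 6 | (S)-6,8-diallyl-7-hydroxy-2-(4-methoxyphenyl)chroman-4-one | COc1ccc([C@@H]2CC(=O)c3cc(CC=C)c(O)c(CC=C)c3O2)cc1
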